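**Strategy.** Everything rests on cutting the O1–C5 bond of the tetrahydrofuran. Ring carbon C4 carries two one-carbon arms that both end at oxygen, ring C5 and the carbinol carbon, so C4 and its two arms can be folded back into an oxetane. A chiral (salen)Co(OTf) Lewis acid (trivalent cobalt) lets the hydroxyl on C2 open that oxetane at one of its two diastereotopic CH2 groups: one operation closes the five-membered ring, sets C4 cis to the arylmethyl group on C3 and frees the CH2OH that becomes the carbinol carbon. The substrate is an acyclic (R)-3-aryl-2-(oxetan-3-yl)propan-1-ol whose single stereocentre comes from an Evans alkylation; the oxetanylacetyl imide is assembled without free oxetan-3-ylacetic acid.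

Key step: step 8

Assumption: one hand of the cobalt catalyst is the cis-selective partner of the (R)-configured substrate; both hands are available, and the one that delivers the cis ring in a first paired run is the one to use.

Assumption: (3-benzyloxy-4-methoxyphenyl)methanol is taken as a catalogue compound; otherwise it is one NaBH4 reduction away from O-benzylisovanillin.

**Route**

Step 1
Reactants: 1 (R)-4-benzyl-2-oxazolidinone
Product: 3 (R)-4-benzyl-3-(bromoacetyl)oxazolidin-2-one, via lithiated oxazolidinone 2 (not isolated)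
Conditions: n-BuLi, THF, −78 °C; then BrCH2COBr, −78 to 0 °C
Reagents that add atoms: bromoacetyl bromide, O=C(Br)CBr
Why: N-acylation of the lithiated oxazolidinone should occur cleanly at the acyl bromide, which is far more electrophilic than the alkyl bromide end of the reagent.

Step 2
Reactants: 3 (R)-4-benzyl-3-(bromoacetyl)oxazolidin-2-one
Product: 4 diethyl {2-[(4R)-4-benzyl-2-oxooxazolidin-3-yl]-2-oxoethyl}phosphonate
Conditions: P(OEt)3 (neat), 90 °C
Reagents that add atoms: triethyl phosphite, CCOP(OCC)OCC
Why: Michaelis–Arbuzov reaction of the primary α-bromo imide with triethyl phosphite should give the imide phosphonate while bromoethane distils off.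

Step 3
Reactants: 4 diethyl {2-[(4R)-4-benzyl-2-oxooxazolidin-3-yl]-2-oxoethyl}phosphonate; 5 oxetan-3-one
Product: 6 (R)-4-benzyl-3-[2-(oxetan-3-ylidene)acetyl]oxazolidin-2-one
Conditions: LiCl, iPr2NEt, MeCN, 0 °C to rt
Reagents that add atoms: none
Why: Horner–Wadsworth–Emmons olefination under Masamune–Roush conditions should work because oxetan-3-one is a strained, strongly electrophilic ketone that cannot give E/Z isomers, and it brings the auxiliary in without passing through free oxetan-3-ylacetic acid, an acid of a class that can isomerize to lactones by attack of the carboxyl group on the ring.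

Step 4
Reactants: 6 (R)-4-benzyl-3-[2-(oxetan-3-ylidene)acetyl]oxazolidin-2-one
Product: 7 (R)-4-benzyl-3-[2-(oxetan-3-yl)acetyl]oxazolidin-2-one
Conditions: H2 (1 atm), 10% Pd/C, EtOAc, rt
Reagents that add atoms: none
Why: Heterogeneous catalytic hydrogenation of the conjugated exocyclic alkene should be fast at 1 atm and leave the oxetane C–O bonds and the C-benzyl group of the auxiliary untouched, with no stereocentre formed.

Step 5
Reactants: 8 (3-benzyloxy-4-methoxyphenyl)methanol
Product: 9 2-(benzyloxy)-4-(bromomethyl)-1-methoxybenzene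
Conditions: PBr3 (0.4 equiv), CH2Cl2, 0 °C; used at once
Reagents that add atoms: phosphorus tribromide, BrP(Br)Br
Why: Bromination of the electron-rich benzylic alcohol with PBr3 (SN2 displacement of the phosphite ester) is routine at 0 °C and spares the aryl benzyl ether.

Step 6
Reactants: 7 (R)-4-benzyl-3-[2-(oxetan-3-yl)acetyl]oxazolidin-2-one; 9 2-(benzyloxy)-4-(bromomethyl)-1-methoxybenzene
Product: 11 (R)-4-benzyl-3-[(2R)-3-(3-benzyloxy-4-methoxyphenyl)-2-(oxetan-3-yl)propanoyl]oxazolidin-2-one, via sodium Z-enolate 10 (not isolated)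
Conditions: NaHMDS, THF, −78 °C; then 9, −78 to −30 °C
Reagents that add atoms: none
Why: Evans alkylation: the chelated sodium (Z)-enolate is shielded on one face by the C4 benzyl group of the (R)-auxiliary, so the reactive benzylic bromide should enter anti to it and set the α-stereocentre as (R) (oxetanyl outranks arylmethyl in the CIP order).

Step 7
Reactants: 11 (R)-4-benzyl-3-[(2R)-3-(3-benzyloxy-4-methoxyphenyl)-2-(oxetan-3-yl)propanoyl]oxazolidin-2-one
Product: 12 (R)-3-(3-benzyloxy-4-methoxyphenyl)-2-(oxetan-3-yl)propan-1-ol
Conditions: LiBH4, H2O (1 equiv), Et2O, 0 °C; basic work-up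
Reagents that add atoms: none
Why: Reductive cleavage of the N-acyl oxazolidinone with LiBH4 (hydride attack at the exocyclic carbonyl) should release the primary alcohol and the recoverable auxiliary at 0 °C without opening the oxetane, and the stereocentre is no longer enolizable once reduced.

Step 8
Reactants: 12 (R)-3-(3-benzyloxy-4-methoxyphenyl)-2-(oxetan-3-yl)propan-1-ol
Product: 13 [(3R,4R)-4-(3-benzyloxy-4-methoxybenzyl)tetrahydrofuran-3-yl]methanol (cis)
Conditions: [trans-N,N′-bis(3,5-di-tert-butylsalicylidene)cyclohexane-1,2-diaminato]Co(OTf) (trivalent cobalt) 5 mol % (the enantiomer that furnishes the cis ring), MeCN (0.1 M), 23 °C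
Reagents that add atoms: none
Why: The cobalt triflate is a chiral Lewis acid that binds the oxetane oxygen, and the tethered primary hydroxyl then displaces that oxygen from the back side at one ring CH2 in a strain-releasing SN2 step, which forms the O1–C5 bond and turns the oxetane oxygen into the exocyclic CH2OH. The closest known reaction type is the enantioselective intramolecular alcoholysis of prochiral 3-substituted oxetanes carrying a two-carbon hydroxyl tether, run with (salen)Co or chiral phosphoric acid catalysts to give 3-(hydroxymethyl)tetrahydrofurans; here that reaction meets a substrate in which the two CH2 groups are diastereotopic instead of enantiotopic. The tetrahydrofuran closes in the 5-exo-tet mode, the only ring size this tether allows. The new stereocentre C4 is defined by which CH2 is attacked and is under catalyst control, the hand of the catalyst being chosen so that it reinforces, or if needed overrides, the small conformational bias exerted by the neighbouring (R) centre C3, which itself is not touched. The step needs diastereotopic-group selectivity for the CH2 whose opening leaves the CH2OH cis to the arylmethyl group and chemoselectivity for oxygen over the electron-rich arene; the substrate secures the latter through its single unhindered primary hydroxyl held two carbons from the ring, and supports the former because the fixed C3 centre makes the two CH2 groups chemically distinct, so the two catalyst hands must give different and separately testable outcomes.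

Step 9
Reactants: 13 [(3R,4R)-4-(3-benzyloxy-4-methoxybenzyl)tetrahydrofuran-3-yl]methanol
Product: 14 (3S,4R)-4-(3-benzyloxy-4-methoxybenzyl)tetrahydrofuran-3-carbaldehyde (cis)
Conditions: Dess–Martin periodinane, NaHCO3, CH2Cl2, 0 °C to rt; crude product used at once
Reagents that add atoms: none
Why: Dess–Martin oxidation under bicarbonate buffering converts the primary alcohol to the aldehyde under neutral, non-enolizing conditions, so the cis α-stereocentre should survive if the aldehyde is taken on without chromatography.

Step 10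
Reactants: 15 5-bromo-2-methoxyphenol
Product: 16 2-(benzyloxy)-4-bromo-1-methoxybenzene
Conditions: BnBr, K2CO3, DMF, rt
Reagents that add atoms: benzyl bromide, BrCc1ccccc1
Why: Williamson ether synthesis on the phenoxide with benzyl bromide is routine and leaves the aryl bromide intact.

Step 11
Reactants: 14 (3S,4R)-4-(3-benzyloxy-4-methoxybenzyl)tetrahydrofuran-3-carbaldehyde; 16 2-(benzyloxy)-4-bromo-1-methoxybenzene
Product: 18 (S)-[3-(benzyloxy)-4-methoxyphenyl][(3S,4R)-4-(3-benzyloxy-4-methoxybenzyl)tetrahydrofuran-3-yl]methanol, via arylmagnesium bromide 17 (not isolated)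
Conditions: 16, Mg, THF, 40 °C; then 14, THF, −78 °C; aq NH4Cl
Reagents that add atoms: none
Why: Grignard addition under Felkin–Anh control: with the ring CH that carries the cis arylmethyl group as the large α-substituent and the reagent passing the α-hydrogen, the aryl group should add to the Re face and give the (S)-carbinol (a magnesium chelate to the ring oxygen would expose the same face), while −78 °C limits enolization of the cis aldehyde.

Step 12
Reactants: 18 (S)-[3-(benzyloxy)-4-methoxyphenyl][(3S,4R)-4-(3-benzyloxy-4-methoxybenzyl)tetrahydrofuran-3-yl]methanol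
Product: 19 (S)-(3-hydroxy-4-methoxyphenyl)[(3S,4R)-4-(3-hydroxy-4-methoxybenzyl)tetrahydrofuran-3-yl]methanol (CNP0108210.1)
Conditions: H2 (1 atm), 10% Pd/C, EtOAc, rt; stopped at full conversion
Reagents that add atoms: none
Why: Catalytic hydrogenolysis of the two aryl benzyl ethers in neutral ethyl acetate at 1 atm should be much faster than cleavage of the secondary benzylic C–OH bond (no acid present, no para-hydroxyl to assist ionization), so both phenols are freed and the three stereocentres stay as set.

**Compound list**

1 | (R)-4-benzyl-2-oxazolidinone | O=C1N[C@H](Cc2ccccc2)CO1 | starting material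
2 | lithium (R)-4-benzyl-2-oxooxazolidin-3-ide | O=C1N([Li])[C@H](Cc2ccccc2)CO1 | intermediate
3 | (R)-4-benzyl-3-(bromoacetyl)oxazolidin-2-one | O=C1N(C(=O)CBr)[C@H](Cc2ccccc2)CO1 | intermediate
4 | diethyl {2-[(4R)-4-benzyl-2-oxooxazolidin-3-yl]-2-oxoethyl}phosphonate | O=C1N(C(=O)CP(=O)(OCC)OCC)[C@H](Cc2ccccc2)CO1 | intermediate
5 | oxetan-3-one | O=C1COC1 | starting material
6 | (R)-4-benzyl-3-[2-(oxetan-3-ylidene)acetyl]oxazolidin-2-one | O=C1N(C(=O)C=C2COC2)[C@H](Cc2ccccc2)CO1 | intermediate
7 | (R)-4-benzyl-3-[2-(oxetan-3-yl)acetyl]oxazolidin-2-one | O=C1N(C(=O)CC2COC2)[C@H](Cc2ccccc2)CO1 | intermediate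
8 | (3-benzyloxy-4-methoxyphenyl)methanol | COc1ccc(CO)cc1OCc1ccccc1 | starting material
9 | 2-(benzyloxy)-4-(bromomethyl)-1-methoxybenzene | COc1ccc(CBr)cc1OCc1ccccc1 | intermediate
10 | sodium (Z)-enolate of 7 | [Na+].[O-]/C(=C\C1COC1)N1C(=O)OC[C@H]1Cc1ccccc1 | intermediate
11 | (R)-4-benzyl-3-[(2R)-3-(3-benzyloxy-4-methoxyphenyl)-2-(oxetan-3-yl)propanoyl]oxazolidin-2-one | COc1ccc(C[C@@H](C(=O)N2C(=O)OC[C@H]2Cc2ccccc2)C2COC2)cc1OCc1ccccc1 | intermediate
12 | (R)-3-(3-benzyloxy-4-methoxyphenyl)-2-(oxetan-3-yl)propan-1-ol | COc1ccc(C[C@@H](CO)C2COC2)cc1OCc1ccccc1 | intermediate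
13 | [(3R,4R)-4-(3-benzyloxy-4-methoxybenzyl)tetrahydrofuran-3-yl]methanol (cis) | COc1ccc(C[C@H]2COC[C@H]2CO)cc1OCc1ccccc1 | intermediate
14 | (3S,4R)-4-(3-benzyloxy-4-methoxybenzyl)tetrahydrofuran-3-carbaldehyde (cis) | COc1ccc(C[C@H]2COC[C@H]2C=O)cc1OCc1ccccc1 | intermediate
15 | 5-bromo-2-methoxyphenol | COc1ccc(Br)cc1O | starting material
16 | 2-(benzyloxy)-4-bromo-1-methoxybenzene | COc1ccc(Br)cc1OCc1ccccc1 | intermediate
17 | [3-(benzyloxy)-4-methoxyphenyl]magnesium bromide | COc1ccc([Mg]Br)cc1OCc1ccccc1 | intermediate
18 | (S)-[3-(benzyloxy)-4-methoxyphenyl][(3S,4R)-4-(3-benzyloxy-4-methoxybenzyl)tetrahydrofuran-3-yl]methanol | COc1ccc(C[C@H]2COC[C@H]2[C@H](O)c2ccc(OC)c(OCc3ccccc3)c2)cc1OCc1ccccc1 | intermediate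
19 | (S)-(3-hydroxy-4-methoxyphenyl)[(3S,4R)-4-(3-hydroxy-4-methoxybenzyl)tetrahydrofuran-3-yl]methanol | COc1ccc(C[C@H]2COC[C@H]2[C@H](O)c2ccc(OC)c(O)c2)cc1O | target

**Step count**

Total step count: 12.
Longest linear sequence: 10 steps (1, 2, 3, 4, 6, 7, 8, 9, 11, 12).

**Steps most likely to fail**

1. Step 8. The hydroxyl may attack the other diastereotopic CH2 and close the trans ring, because the substrate's own conformational preference could oppose the catalyst. An uncatalysed or acid-promoted background opening, or attack of the electron-rich arene on the activated oxetane, could erode the outcome further. The fallback sets out from bromide 9 and comes back at alcohol 13, and fixes cis by syn addition of hydrogen instead of by group selection.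
   - Zinc insertion into 9 (Zn dust, LiCl, THF) should give [3-(benzyloxy)-4-methoxybenzyl]zinc bromide F1.
   - Commercial methyl 4-oxotetrahydrofuran-3-carboxylate is converted with Tf2O and iPr2NEt into methyl 4-{[(trifluoromethyl)sulfonyl]oxy}-2,5-dihydrofuran-3-carboxylate F2.
   - Negishi coupling of the two with Pd(PPh3)4 (zerovalent palladium) should give methyl 4-(3-benzyloxy-4-methoxybenzyl)-2,5-dihydrofuran-3-carboxylate F3.
   - Saponification with LiOH gives 4-(3-benzyloxy-4-methoxybenzyl)-2,5-dihydrofuran-3-carboxylic acid F4.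
   - Carboxylate-directed asymmetric hydrogenation with Ru(OAc)2[(R)-BINAP] (divalent ruthenium; ligand hand to be confirmed) adds H2 to one face of the ring alkene and should give (3S,4R)-4-(3-benzyloxy-4-methoxybenzyl)tetrahydrofuran-3-carboxylic acid F5, cis by necessity.
   - LiAlH4 reduction returns 13.

2. Step 11. Facial selectivity at the carbonyl may be poor if the two ring carbons flanking the α-centre are not differentiated well enough, and the basic Grignard reagent may enolize the cis aldehyde and epimerize it towards trans. The fallback sets out from aldehyde 14 and comes back at 18, and replaces substrate control by ligand control with a non-basic reagent.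
   - 3-(Benzyloxy)-4-methoxyphenylboronic acid and Et2Zn (toluene, 60 °C) should give [3-(benzyloxy)-4-methoxyphenyl](ethyl)zinc F6.
   - F6 is added to 14 at 0 °C in the presence of a chiral amino alcohol ligand (MIB, in the hand that delivers the aryl group to the Re face), transferring aryl in preference to ethyl.

3. Step 12. Over-reduction may occur: the benzylic C–O bond of the secondary alcohol may be hydrogenolysed along with the benzyl ethers if the reaction runs long or traces of acid are present. The fallback sets out from alcohol 13 and phenol 15 and comes back at 19, and moves all hydrogenolysis to a stage where no benzylic alcohol exists.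
   - Hydrogenolysis of 13 (H2, Pd/C) gives [(3R,4R)-4-(3-hydroxy-4-methoxybenzyl)tetrahydrofuran-3-yl]methanol F7.
   - Phenol-selective allylation (allyl bromide, K2CO3, acetone) gives [(3R,4R)-4-(3-allyloxy-4-methoxybenzyl)tetrahydrofuran-3-yl]methanol F8.
   - Dess–Martin oxidation gives (3S,4R)-4-(3-allyloxy-4-methoxybenzyl)tetrahydrofuran-3-carbaldehyde F9.
   - Phenol 15 is allylated to 2-(allyloxy)-4-bromo-1-methoxybenzene F10 and converted with Mg into [3-(allyloxy)-4-methoxyphenyl]magnesium bromide F11.
   - Addition of F11 to F9 at −78 °C should give (S)-[3-(allyloxy)-4-methoxyphenyl][(3S,4R)-4-(3-allyloxy-4-methoxybenzyl)tetrahydrofuran-3-yl]methanol F12.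
   - Deallylation with Pd(PPh3)4 (zerovalent palladium) and morpholine, which uses no hydrogen, gives 19.

Further compounds
F1 | step 8 | [3-(benzyloxy)-4-methoxybenzyl]zinc bromide | COc1ccc(C[Zn]Br)cc1OCc1ccccc1
F2 | step 8 | methyl 4-{[(trifluoromethyl)sulfonyl]oxy}-2,5-dihydrofuran-3-carboxylate | COC(=O)C1=C(OS(=O)(=O)C(F)(F)F)COC1
F3 | step 8 | methyl 4-(3-benzyloxy-4-methoxybenzyl)-2,5-dihydrofuran-3-carboxylate | COC(=O)C1=C(Cc2ccc(OC)c(OCc3ccccc3)c2)COC1
F4 | step 8 | 4-(3-benzyloxy-4-methoxybenzyl)-2,5-dihydrofuran-3-carboxylic acid | OC(=O)C1=C(Cc2ccc(OC)c(OCc3ccccc3)c2)COC1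
F5 | step 8 | (3S,4R)-4-(3-benzyloxy-4-methoxybenzyl)tetrahydrofuran-3-carboxylic acid | COc1ccc(C[C@H]2COC[C@H]2C(=O)O)cc1OCc1ccccc1
F6 | step 11 | [3-(benzyloxy)-4-methoxyphenyl](ethyl)zinc | CC[Zn]c1ccc(OC)c(OCc2ccccc2)c1
F7 | step 12 | [(3R,4R)-4-(3-hydroxy-4-methoxybenzyl)tetrahydrofuran-3-yl]methanol | COc1ccc(C[C@H]2COC[C@H]2CO)cc1O
F8 | step 12 | [(3R,4R)-4-(3-allyloxy-4-methoxybenzyl)tetrahydrofuran-3-yl]methanol | C=CCOc1cc(C[C@H]2COC[C@H]2CO)ccc1OC
F9 | step 12 | (3S,4R)-4-(3-allyloxy-4-methoxybenzyl)tetrahydrofuran-3-carbaldehyde | C=CCOc1cc(C[C@H]2COC[C@H]2C=O)ccc1OC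
F10 | step 12 | 2-(allyloxy)-4-bromo-1-methoxybenzene | C=CCOc1cc(Br)ccc1OC
F11 | step 12 | [3-(allyloxy)-4-methoxyphenyl]magnesium bromide | C=CCOc1cc([Mg]Br)ccc1OC
F12 | step 12 | (S)-[3-(allyloxy)-4-methoxyphenyl][(3S,4R)-4-(3-allyloxy-4-methoxybenzyl)tetrahydrofuran-3-yl]methanol | C=CCOc1cc(C[C@H]2COC[C@H]2[C@H](O)c2ccc(OC)c(OCC=C)c2)ccc1OC
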